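## Retrosynthetic overview

1. 28 ⇐ 27: the last step is a Shi epoxidation of the C3=C4 E-olefin of the finished macrocycle, so the epoxide is formed last.
2. 27 ⇐ 26: a new Cr/Ni-catalysed asymmetric branched alkyne–aldehyde reductive macrocyclisation makes the C7–C8 bond, the C7 carbinol, the C8=C19 methylene and the 14-membered ring (formed second).
3. 26 ⇐ 24 ⇐ 22 + 21: a chelation-controlled indium Barbier allylation followed by lactonisation makes the C1–C14 bond, sets C1 and C14 and closes the α-methylene-γ-lactone (formed first).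
4. West piece 10 (C8–C14) comes from an Evans syn aldol (C12, C13) and a Cu-catalysed alkyl–alkyl coupling; east piece 21 (C1–C7, C15–C17) from Negishi carboalumination/oxirane opening, vinylalumination and allylic bromination.
5. Ring order: γ-lactone (step 12) → 14-membered carbocycle (step 15) → epoxide (step 16).

Atom labels (cembrane numbering): ring C1–C14; C1 = lactone CH carrying C15(=C17H2)–C16(=O)–O; C3/C4 = epoxide (C18 methyl on C4); C7 = CHOH; C8 = C(=C19H2); C12 = CH(C20H3); C13 = CHOH; C14 = CH–O of the lactone. Target descriptors: 1S,3R,4R,7R,12S,13R,14R.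

Assumption: in step 15 the (4S)-ligand is taken to give the (7R)-alcohol; if the sense of induction is the opposite, the (4R)-ligand is used with nothing else changed.

## Route

Step 1
Reactants: 1 (R)-4-benzyl-3-propionyloxazolidin-2-one; 2 acrolein
Product: 3 (R)-4-benzyl-3-[(2R,3S)-3-hydroxy-2-methylpent-4-enoyl]oxazolidin-2-one
Conditions: Bu2BOTf, i-Pr2NEt, CH2Cl2, −78 → 0 °C; then 2, −78 → 0 °C; aq. NaH2PO4/Na2HPO4 (pH 7), MeOH, H2O2, 0 °C
Reagents that add atoms: none
Why: Evans syn aldol through the Z-boron enolate and a Zimmerman–Traxler chair, in which the (R)-benzyl auxiliary sets C12 and C13 (syn methyl/hydroxyl, 2R,3S in 3).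

Step 2
Reactants: 3 (R)-4-benzyl-3-[(2R,3S)-3-hydroxy-2-methylpent-4-enoyl]oxazolidin-2-one
Product: 4 (R)-4-benzyl-3-[(2R,3S)-3-(tert-butyldimethylsilyloxy)-2-methylpent-4-enoyl]oxazolidin-2-one
Conditions: TBSOTf, 2,6-lutidine, CH2Cl2, −78 → 0 °C
Reagents that add atoms: tert-butyldimethylsilyl trifluoromethanesulfonate, CC(C)(C)[Si](C)(C)OS(=O)(=O)C(F)(F)F
Why: Silyl triflate/lutidine silylation of the hindered secondary alcohol is routine and prevents retro-aldol in the next steps.

Step 3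
Reactants: 4 (R)-4-benzyl-3-[(2R,3S)-3-(tert-butyldimethylsilyloxy)-2-methylpent-4-enoyl]oxazolidin-2-one
Product: 5 (2S,3S)-3-(tert-butyldimethylsilyloxy)-2-methylpent-4-en-1-ol
Conditions: LiBH4, MeOH (1 equiv), Et2O, 0 °C
Reagents that add atoms: none
Why: Reductive removal of the oxazolidinone with LiBH4 gives the primary alcohol without epimerising C12.

Step 4
Reactants: 5 (2S,3S)-3-(tert-butyldimethylsilyloxy)-2-methylpent-4-en-1-ol
Product: 6 tert-butyl{[(3S,4R)-5-iodo-4-methylpent-1-en-3-yl]oxy}dimethylsilane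
Conditions: I2, PPh3, imidazole, CH2Cl2, 0 °C → rt
Reagents that add atoms: iodine, II
Why: Appel-type iodination of a primary alcohol proceeds under neutral conditions and leaves both stereocentres untouched.

Step 5
Reactants: 6 tert-butyl{[(3S,4R)-5-iodo-4-methylpent-1-en-3-yl]oxy}dimethylsilane; 7 (4-bromobut-1-yn-1-yl)trimethylsilane
Product: 9 tert-butyldimethyl{[(3S,4S)-4-methyl-9-(trimethylsilyl)non-1-en-8-yn-3-yl]oxy}silane, via Grignard reagent 8 (not isolated)
Conditions: 7, Mg, THF, 40 °C; then 6, Li2CuCl4 (5 mol %), THF, −20 → 0 °C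
Reagents that add atoms: none
Why: Kochi-type copper-catalysed sp3–sp3 coupling of a primary iodide with an alkyl Grignard reagent forms the C10–C11 bond, as is routine for β-branched iodides of this kind.

Step 6
Reactants: 9 tert-butyldimethyl{[(3S,4S)-4-methyl-9-(trimethylsilyl)non-1-en-8-yn-3-yl]oxy}silane
Product: 10 (3S,4S)-4-methylnon-1-en-8-yn-3-ol
Conditions: Bu4NF (2.5 equiv), THF, 0 °C → rt
Reagents that add atoms: none
Why: Fluoride cleaves both the O–Si and the C(sp)–Si bond in one operation, releasing the free allylic alcohol needed for chelation later.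

Step 7
Reactants: 11 pent-4-yn-1-ol
Product: 12 tert-butyldimethyl(pent-4-yn-1-yloxy)silane
Conditions: TBSCl, imidazole, CH2Cl2, rt
Reagents that add atoms: tert-butyldimethylsilyl chloride, CC(C)(C)[Si](C)(C)Cl
Why: Standard silyl protection of a primary alcohol that withstands the organoaluminium chemistry to follow.

Step 8
Reactants: 12 tert-butyldimethyl(pent-4-yn-1-yloxy)silane; 13 oxirane
Product: 16 (E)-7-(tert-butyldimethylsilyloxy)-4-methylhept-3-en-1-ol, via alkenylalane 14 (not isolated), via lithium alkenylalanate 15 (not isolated)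
Conditions: Me3Al (2.5 equiv), Cp2ZrCl2 (25 mol %), CH2Cl2, 0 °C → rt; volatiles removed; hexane, n-BuLi, 0 °C; then 13, THF, −30 °C → rt
Reagents that add atoms: trimethylaluminium, C[Al](C)C
Why: Negishi zirconium-catalysed carboalumination adds methyl and aluminium syn across the alkyne, fixing the E geometry of C3=C4 with the C18 methyl, and the derived alanate opens oxirane with retention of olefin geometry.

Step 9
Reactants: 16 (E)-7-(tert-butyldimethylsilyloxy)-4-methylhept-3-en-1-ol
Product: 17 (E)-7-(tert-butyldimethylsilyloxy)-4-methylhept-3-enal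
Conditions: Dess–Martin periodinane, NaHCO3, CH2Cl2, 0 °C → rt; used at once
Reagents that add atoms: none
Why: Buffered Dess–Martin oxidation is non-basic, so the β,γ-unsaturated aldehyde is obtained without migration of the olefin into conjugation.

Step 10
Reactants: 17 (E)-7-(tert-butyldimethylsilyloxy)-4-methylhept-3-enal; 18 methyl propiolate
Product: 20 methyl (E)-9-(tert-butyldimethylsilyloxy)-3-hydroxy-6-methyl-2-methylidenenon-5-enoate (racemic at C-3), via aluminoacrylate 19 (not isolated)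
Conditions: i-Bu2AlH, HMPA, THF, 0 °C, then 18, 0 °C; then 17, 0 °C → rt; aq. NH4Cl
Reagents that add atoms: none
Why: Vinylalumination (hydroalumination of the propiolate, then 1,2-addition of the α-aluminoacrylate) gives the Baylis–Hillman-type adduct quickly and without amine base, so the sensitive aldehyde does not isomerise; the new carbinol centre is removed in step 11.

Step 11
Reactants: 20 methyl (E)-9-(tert-butyldimethylsilyloxy)-3-hydroxy-6-methyl-2-methylidenenon-5-enoate
Product: 21 methyl (2Z,5E)-2-(bromomethyl)-9-(tert-butyldimethylsilyloxy)-6-methylnona-2,5-dienoate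
Conditions: NBS, Me2S, CH2Cl2, 0 °C (premixed), then 20, 0 °C → rt
Reagents that add atoms: N-bromosuccinimide, O=C1CCC(=O)N1Br
Why: Corey–Kim-type SN2′ bromination of a Baylis–Hillman alcohol gives the thermodynamically preferred Z-2-(bromomethyl)enoate (chain trans to the ester), the geometry required for a cis-lactone.

Step 12
Reactants: 10 (3S,4S)-4-methylnon-1-en-8-yn-3-ol; 21 methyl (2Z,5E)-2-(bromomethyl)-9-(tert-butyldimethylsilyloxy)-6-methylnona-2,5-dienoate
Product: 24 (4S,5R)-4-[(E)-6-(tert-butyldimethylsilyloxy)-3-methylhex-2-en-1-yl]-5-[(1R,2S)-1-hydroxy-2-methylhept-6-yn-1-yl]-3-methylidenedihydrofuran-2(3H)-one, via hydroxy aldehyde 22 (not isolated), via hydroxy ester 23 (not isolated)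
Conditions: 10, O3, CH2Cl2/MeOH 5:1, −78 °C (Sudan red 7B end point), then Me2S, → rt, concentrate; 21, In powder, THF/H2O 1:1, rt; then pyridinium p-toluenesulfonate (10 mol %), CH2Cl2, rt
Reagents that add atoms: ozone, [O-][O+]=O
Why: Ozone cleaves the vinyl group much faster than the terminal alkyne, and the aqueous indium Barbier allylation of the free α-hydroxy aldehyde then proceeds under chelation control (13,14-syn, setting C14) through a chair transition state in which the Z-allyl geometry gives the 1,14-syn adduct (setting C1), so acid-catalysed lactonisation delivers the cis-fused α-methylene-γ-lactone.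

Step 13
Reactants: 24 (4S,5R)-4-[(E)-6-(tert-butyldimethylsilyloxy)-3-methylhex-2-en-1-yl]-5-[(1R,2S)-1-hydroxy-2-methylhept-6-yn-1-yl]-3-methylidenedihydrofuran-2(3H)-one
Product: 25 (4S,5R)-4-[(E)-6-hydroxy-3-methylhex-2-en-1-yl]-5-[(1R,2S)-1-hydroxy-2-methylhept-6-yn-1-yl]-3-methylidenedihydrofuran-2(3H)-one
Conditions: HF·pyridine, pyridine, THF, 0 °C → rt
Reagents that add atoms: none
Why: Buffered HF·pyridine removes the primary silyl ether without base, so the methylene lactone is not exposed to nucleophilic fluoride or alkoxide.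

Step 14
Reactants: 25 (4S,5R)-4-[(E)-6-hydroxy-3-methylhex-2-en-1-yl]-5-[(1R,2S)-1-hydroxy-2-methylhept-6-yn-1-yl]-3-methylidenedihydrofuran-2(3H)-one
Product: 26 (E)-6-{(2R,3S)-2-[(1R,2S)-1-hydroxy-2-methylhept-6-yn-1-yl]-4-methylidene-5-oxotetrahydrofuran-3-yl}-4-methylhex-4-enal
Conditions: 2,2,6,6-tetramethylpiperidin-1-oxyl (10 mol %), PhI(OAc)2, CH2Cl2, rt
Reagents that add atoms: none
Why: Oxoammonium (TEMPO/PhI(OAc)2) oxidation is selective for the primary C7 alcohol over the hindered secondary C13 alcohol, so no protecting group is needed.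

Step 15
Reactants: 26 (E)-6-{(2R,3S)-2-[(1R,2S)-1-hydroxy-2-methylhept-6-yn-1-yl]-4-methylidene-5-oxotetrahydrofuran-3-yl}-4-methylhex-4-enal
Product: 27 (1S,3E,7R,12S,13R,14R)-7,13-dihydroxycembra-3,8(19),15(17)-trien-16,14-olide (the target without the epoxide oxygen)
Conditions: CrCl2 (20 mol %), N-{2-[(4S)-4-isopropyl-4,5-dihydro-1,3-oxazol-2-yl]-6-methylphenyl}methanesulfonamide (22 mol %), Et3N (22 mol %), NiCl2(PPh3)2 (10 mol %), Mn (3 equiv), 2,4,6-collidine·HCl (2.5 equiv), LiCl, MeCN/THF 3:1, rt, 26 added by syringe pump over 12 h to 2 mM; aq. NaHCO3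
Reagents that add atoms: none
Why: Proposed new method: a chromium-catalysed, nickel-co-catalysed enantioselective branched (Markovnikov) reductive coupling of a terminal alkyne with an aldehyde, run as a macrocyclisation; zerovalent nickel (from NiCl2(PPh3)2 and Mn) binds the terminal alkyne and is protonated by collidinium at the terminal carbon to give the 1,1-disubstituted alkenylnickel chloride with nickel on C8, which transmetalates to the sulfonamide-bound trivalent chromium to give the same 2-alkenylchromium species that arises from a 2-iodoalkene; this adds only to the aldehyde (not to the lactone or the enoate) inside the chiral ligand sphere, closing the 14-membered ring, creating the C8=C19 methylene and setting C7 as R, after which collidinium protonates the chromium alkoxide and Mn regenerates divalent chromium; the closest known reactions are the stoichiometric CrCl2/catalytic-nickel reductive coupling of terminal alkynes with aldehydes in wet DMF that gives 2-substituted allylic alcohols, and catalytic asymmetric Ni/Cr (Nozaki–Hiyama–Kishi) couplings and macrocyclisations of 2-haloalkenes with sulfonamide ligands, with proton-driven chromium turnover as in photoredox chromium allylations.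

Step 16
Reactants: 27 (1S,3E,7R,12S,13R,14R)-7,13-dihydroxycembra-3,8(19),15(17)-trien-16,14-olide
Product: 28 (1S,3R,4R,7R,12S,13R,14R)-3,4-epoxy-7,13-dihydroxycembra-8(19),15(17)-dien-16,14-olide (CNP0124069.1)
Conditions: 1,2:4,5-di-O-isopropylidene-β-D-erythro-2,3-hexodiulo-2,6-pyranose (1 equiv), Oxone (2KHSO5·KHSO4·K2SO4), NaHCO3, Bu4NHSO4, MeCN/dimethoxymethane/H2O, pH ≈ 8, 0 °C
Reagents that add atoms: potassium peroxymonosulfate, [K+].[O-]S(=O)(=O)OO
Why: Shi asymmetric epoxidation, in which the chiral dioxirane attacks the electron-rich trisubstituted E-olefin in preference to the 1,1-disubstituted allylic olefin and the electron-poor methylene lactone, and the D-fructose-derived ketone delivers the (3R,4R)-epoxide through the spiro transition state; pH 8 protects the lactone.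

## Compound list

1 | (R)-4-benzyl-3-propionyloxazolidin-2-one | CCC(=O)N1[C@H](Cc2ccccc2)COC1=O | starting material
2 | acrolein | C=CC=O | starting material
3 | (R)-4-benzyl-3-[(2R,3S)-3-hydroxy-2-methylpent-4-enoyl]oxazolidin-2-one | O=C(N1[C@H](Cc2ccccc2)COC1=O)[C@H](C)[C@@H](O)C=C | intermediate
4 | (R)-4-benzyl-3-[(2R,3S)-3-(tert-butyldimethylsilyloxy)-2-methylpent-4-enoyl]oxazolidin-2-one | O=C(N1[C@H](Cc2ccccc2)COC1=O)[C@H](C)[C@@H](O[Si](C)(C)C(C)(C)C)C=C | intermediate
5 | (2S,3S)-3-(tert-butyldimethylsilyloxy)-2-methylpent-4-en-1-ol | OC[C@H](C)[C@@H](O[Si](C)(C)C(C)(C)C)C=C | intermediate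
6 | tert-butyl{[(3S,4R)-5-iodo-4-methylpent-1-en-3-yl]oxy}dimethylsilane | IC[C@H](C)[C@@H](O[Si](C)(C)C(C)(C)C)C=C | intermediate
7 | (4-bromobut-1-yn-1-yl)trimethylsilane | C[Si](C)(C)C#CCCBr | starting material
8 | [4-(trimethylsilyl)but-3-yn-1-yl]magnesium bromide | C[Si](C)(C)C#CCC[Mg]Br | intermediate
9 | tert-butyldimethyl{[(3S,4S)-4-methyl-9-(trimethylsilyl)non-1-en-8-yn-3-yl]oxy}silane | C[Si](C)(C)C#CCCC[C@H](C)[C@@H](O[Si](C)(C)C(C)(C)C)C=C | intermediate
10 | (3S,4S)-4-methylnon-1-en-8-yn-3-ol | C#CCCC[C@H](C)[C@@H](O)C=C | intermediate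
11 | pent-4-yn-1-ol | C#CCCCO | starting material
12 | tert-butyldimethyl(pent-4-yn-1-yloxy)silane | C#CCCCO[Si](C)(C)C(C)(C)C | intermediate
13 | oxirane | C1CO1 | starting material
14 | (E)-[5-(tert-butyldimethylsilyloxy)-2-methylpent-1-en-1-yl]dimethylalane | C[Al](C)/C=C(\C)CCCO[Si](C)(C)C(C)(C)C | intermediate
15 | lithium butyl[(E)-5-(tert-butyldimethylsilyloxy)-2-methylpent-1-en-1-yl]dimethylaluminate | [Li+].CCCC[Al-](C)(C)/C=C(\C)CCCO[Si](C)(C)C(C)(C)C | intermediate
16 | (E)-7-(tert-butyldimethylsilyloxy)-4-methylhept-3-en-1-ol | OCC/C=C(\C)CCCO[Si](C)(C)C(C)(C)C | intermediate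
17 | (E)-7-(tert-butyldimethylsilyloxy)-4-methylhept-3-enal | O=CC/C=C(\C)CCCO[Si](C)(C)C(C)(C)C | intermediate
18 | methyl propiolate | C#CC(=O)OC | starting material
19 | methyl 2-(diisobutylalumanyl)acrylate | C=C([Al](CC(C)C)CC(C)C)C(=O)OC | intermediate
20 | methyl (E)-9-(tert-butyldimethylsilyloxy)-3-hydroxy-6-methyl-2-methylidenenon-5-enoate (racemic at C-3) | C=C(C(=O)OC)C(O)C/C=C(\C)CCCO[Si](C)(C)C(C)(C)C | intermediate
21 | methyl (2Z,5E)-2-(bromomethyl)-9-(tert-butyldimethylsilyloxy)-6-methylnona-2,5-dienoate | BrC/C(C(=O)OC)=C\C/C=C(\C)CCCO[Si](C)(C)C(C)(C)C | intermediate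
22 | (2R,3S)-2-hydroxy-3-methyloct-7-ynal | C#CCCC[C@H](C)[C@@H](O)C=O | intermediate
23 | methyl (3S,4R,5R,6S)-3-[(E)-6-(tert-butyldimethylsilyloxy)-3-methylhex-2-en-1-yl]-4,5-dihydroxy-6-methyl-2-methylideneundec-10-ynoate | C#CCCC[C@H](C)[C@@H](O)[C@H](O)[C@H](C(=C)C(=O)OC)C/C=C(\C)CCCO[Si](C)(C)C(C)(C)C | intermediate
24 | (4S,5R)-4-[(E)-6-(tert-butyldimethylsilyloxy)-3-methylhex-2-en-1-yl]-5-[(1R,2S)-1-hydroxy-2-methylhept-6-yn-1-yl]-3-methylidenedihydrofuran-2(3H)-one | C#CCCC[C@H](C)[C@@H](O)[C@@H]1OC(=O)C(=C)[C@@H]1C/C=C(\C)CCCO[Si](C)(C)C(C)(C)C | intermediate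
25 | (4S,5R)-4-[(E)-6-hydroxy-3-methylhex-2-en-1-yl]-5-[(1R,2S)-1-hydroxy-2-methylhept-6-yn-1-yl]-3-methylidenedihydrofuran-2(3H)-one | C#CCCC[C@H](C)[C@@H](O)[C@@H]1OC(=O)C(=C)[C@@H]1C/C=C(\C)CCCO | intermediate
26 | (E)-6-{(2R,3S)-2-[(1R,2S)-1-hydroxy-2-methylhept-6-yn-1-yl]-4-methylidene-5-oxotetrahydrofuran-3-yl}-4-methylhex-4-enal | C#CCCC[C@H](C)[C@@H](O)[C@@H]1OC(=O)C(=C)[C@@H]1C/C=C(\C)CCC=O | intermediate
27 | (1S,3E,7R,12S,13R,14R)-7,13-dihydroxycembra-3,8(19),15(17)-trien-16,14-olide | C=C1CCC[C@H](C)[C@@H](O)[C@@H]2OC(=O)C(=C)[C@@H]2C/C=C(\C)CC[C@H]1O | intermediate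
28 | (1S,3R,4R,7R,12S,13R,14R)-3,4-epoxy-7,13-dihydroxycembra-8(19),15(17)-dien-16,14-olide (CNP0124069.1) | C=C1CCC[C@H](C)[C@@H](O)[C@@H]2OC(=O)C(=C)[C@@H]2C[C@H]2O[C@]2(C)CC[C@H]1O | target

## Step count and risk

Total steps: 16. Longest linear sequence: 11 (steps 1–6, then 12–16); the east branch (steps 7–11) joins at step 12.

**Step 15 (the proposed new macrocyclisation).** The risks are failure of the Markovnikov hydrometalation, loss of the ligand from chromium under the protic turnover conditions, and nickel hydride reduction of the methylene lactone. The fallback uses known chemistry, sets out from 26 and comes back at 27. The C13 hydroxyl of 26 is silylated (Et3SiCl, imidazole, CH2Cl2) to give (E)-4-methyl-6-{(2R,3S)-4-methylidene-2-[(1R,2S)-2-methyl-1-(triethylsilyloxy)hept-6-yn-1-yl]-5-oxotetrahydrofuran-3-yl}hex-4-enal F1. This is cyclised by the known nickel-catalysed exo-selective reductive macrocyclisation of terminal ynals: Ni(cod)2 (30 mol %), the bulky carbene 1,3-bis(2,6-diisopropylphenyl)-4,5-diphenylimidazolidin-2-ylidene (from its tetrafluoroborate and KOt-Bu, one enantiomer of the C2-symmetric backbone), i-Pr3SiH, THF, rt, slow addition. Oxidative cyclisation of zerovalent nickel with alkyne and aldehyde places the new bond on the internal alkyne carbon and the silane traps the C7 oxygen, giving the 13-O-triethylsilyl 7-O-triisopropylsilyl ether of 27 F2. HF·pyridine (THF, rt) removes both silyl groups and returns 27.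

**Step 12 (ozonolysis, indium allylation, lactonisation).** The risks are handling of the free α-hydroxy aldehyde and the level of chelation control. The fallback sets out from 9 and comes back at 25; it replaces substrate (chelation) control in water by catalyst control on a stable, protected aldehyde.
- K2CO3 in MeOH removes only the alkynyl silyl group of 9 to give tert-butyldimethyl{[(3S,4S)-4-methylnon-1-en-8-yn-3-yl]oxy}silane F3.
- Ozonolysis (O3, CH2Cl2, −78 °C; Me2S) gives the isolable (2R,3S)-2-(tert-butyldimethylsilyloxy)-3-methyloct-7-ynal F4.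
- F4 and 21 are joined by a catalytic asymmetric chromium-mediated 2-(alkoxycarbonyl)allylation (CrCl2 10 mol %, the sulfonamide ligand of step 15 in the antipode that overrides the Felkin preference, Et3N, Mn, Cp2ZrCl2, MeCN, rt) to give methyl (3S,4R,5R,6S)-5-(tert-butyldimethylsilyloxy)-3-[(E)-6-(tert-butyldimethylsilyloxy)-3-methylhex-2-en-1-yl]-4-hydroxy-6-methyl-2-methylideneundec-10-ynoate F5.
- Pyridinium p-toluenesulfonate in CH2Cl2 closes F5 to (4S,5R)-4-[(E)-6-(tert-butyldimethylsilyloxy)-3-methylhex-2-en-1-yl]-5-[(1R,2S)-1-(tert-butyldimethylsilyloxy)-2-methylhept-6-yn-1-yl]-3-methylidenedihydrofuran-2(3H)-one F6.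
- HF·pyridine removes both silyl ethers and returns 25.

**Step 16 (late Shi epoxidation on the macrocycle).** The risks are that the ring conformation opposes the reagent's facial preference, and over-oxidation of the C8=C19 olefin. The fallback sets out from 24 and comes back at 28; it moves the epoxidation to the acyclic stage, where Shi control is most dependable.
- 24 is epoxidised under the conditions of step 16 to (4S,5R)-4-({(2R,3R)-3-[3-(tert-butyldimethylsilyloxy)propyl]-3-methyloxiran-2-yl}methyl)-5-[(1R,2S)-1-hydroxy-2-methylhept-6-yn-1-yl]-3-methylidenedihydrofuran-2(3H)-one F7.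
- Bu4NF buffered with AcOH (THF, 0 °C; no acid stronger than AcOH, to avoid tetrahydrofuran formation from the epoxy alcohol) gives (4S,5R)-4-{[(2R,3R)-3-(3-hydroxypropyl)-3-methyloxiran-2-yl]methyl}-5-[(1R,2S)-1-hydroxy-2-methylhept-6-yn-1-yl]-3-methylidenedihydrofuran-2(3H)-one F8.
- 2,2,6,6-Tetramethylpiperidin-1-oxyl/PhI(OAc)2 gives 3-[(2R,3R)-3-({(2R,3S)-2-[(1R,2S)-1-hydroxy-2-methylhept-6-yn-1-yl]-4-methylidene-5-oxotetrahydrofuran-3-yl}methyl)-2-methyloxiran-2-yl]propanal F9.
- Ring closure of F9 under the conditions of step 15 gives 28 directly.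

## Further compounds

F1 | step 15 | (E)-4-methyl-6-{(2R,3S)-4-methylidene-2-[(1R,2S)-2-methyl-1-(triethylsilyloxy)hept-6-yn-1-yl]-5-oxotetrahydrofuran-3-yl}hex-4-enal | C#CCCC[C@H](C)[C@@H](O[Si](CC)(CC)CC)[C@@H]1OC(=O)C(=C)[C@@H]1C/C=C(\C)CCC=O
F2 | step 15 | 13-O-triethylsilyl 7-O-triisopropylsilyl ether of 27 | C=C1CCC[C@H](C)[C@@H](O[Si](CC)(CC)CC)[C@@H]2OC(=O)C(=C)[C@@H]2C/C=C(\C)CC[C@H]1O[Si](C(C)C)(C(C)C)C(C)C
F3 | step 12 | tert-butyldimethyl{[(3S,4S)-4-methylnon-1-en-8-yn-3-yl]oxy}silane | C#CCCC[C@H](C)[C@@H](O[Si](C)(C)C(C)(C)C)C=C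
F4 | step 12 | (2R,3S)-2-(tert-butyldimethylsilyloxy)-3-methyloct-7-ynal | C#CCCC[C@H](C)[C@@H](O[Si](C)(C)C(C)(C)C)C=O
F5 | step 12 | methyl (3S,4R,5R,6S)-5-(tert-butyldimethylsilyloxy)-3-[(E)-6-(tert-butyldimethylsilyloxy)-3-methylhex-2-en-1-yl]-4-hydroxy-6-methyl-2-methylideneundec-10-ynoate | C#CCCC[C@H](C)[C@@H](O[Si](C)(C)C(C)(C)C)[C@H](O)[C@H](C(=C)C(=O)OC)C/C=C(\C)CCCO[Si](C)(C)C(C)(C)C
F6 | step 12 | (4S,5R)-4-[(E)-6-(tert-butyldimethylsilyloxy)-3-methylhex-2-en-1-yl]-5-[(1R,2S)-1-(tert-butyldimethylsilyloxy)-2-methylhept-6-yn-1-yl]-3-methylidenedihydrofuran-2(3H)-one | C#CCCC[C@H](C)[C@@H](O[Si](C)(C)C(C)(C)C)[C@@H]1OC(=O)C(=C)[C@@H]1C/C=C(\C)CCCO[Si](C)(C)C(C)(C)C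
F7 | step 16 | (4S,5R)-4-({(2R,3R)-3-[3-(tert-butyldimethylsilyloxy)propyl]-3-methyloxiran-2-yl}methyl)-5-[(1R,2S)-1-hydroxy-2-methylhept-6-yn-1-yl]-3-methylidenedihydrofuran-2(3H)-one | C#CCCC[C@H](C)[C@@H](O)[C@@H]1OC(=O)C(=C)[C@@H]1C[C@H]1O[C@]1(C)CCCO[Si](C)(C)C(C)(C)C
F8 | step 16 | (4S,5R)-4-{[(2R,3R)-3-(3-hydroxypropyl)-3-methyloxiran-2-yl]methyl}-5-[(1R,2S)-1-hydroxy-2-methylhept-6-yn-1-yl]-3-methylidenedihydrofuran-2(3H)-one | C#CCCC[C@H](C)[C@@H](O)[C@@H]1OC(=O)C(=C)[C@@H]1C[C@H]1O[C@]1(C)CCCO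
F9 | step 16 | 3-[(2R,3R)-3-({(2R,3S)-2-[(1R,2S)-1-hydroxy-2-methylhept-6-yn-1-yl]-4-methylidene-5-oxotetrahydrofuran-3-yl}methyl)-2-methyloxiran-2-yl]propanal | C#CCCC[C@H](C)[C@@H](O)[C@@H]1OC(=O)C(=C)[C@@H]1C[C@H]1O[C@]1(C)CCC=O
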